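## Retrosynthetic overview

1. β-Tocopherol 15 ⇐ benzyl ether 14 (hydrogenolysis); the C2 methyl of 14 ⇐ the CH2CO2H arm of chroman-2-acetic acid 11 (reductive decarboxylation).
2. 11 ⇐ bridged lactone 10 (reduction of the benzylic C4–O bond) ⇐ bridged lactol 9 (oxidation).
3. 9 ⇐ salicylaldehyde 3 + (7R,11R)-phytenal 5: intermolecular vinylogous aldol (C3–C4 bond) through the dienamine of 5, then oxa-Michael closure (O1–C2, sets C2) and lactol trapping.
4. 3 ⇐ 2,5-dimethylhydroquinone 1 (monobenzylation, ortho-formylation); 5 ⇐ natural phytol 4 (both side-chain stereocentres from the chiral pool).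
5. Ring order: the aromatic ring is bought; the pyran ring closes in the key step, the temporary lactol ring directly after it; that extra ring is opened again in step 6.

Assumption: natural (2E,7R,11R)-phytol is bought as a single stereoisomer, and the (R)-catalyst of step 4 is taken to give the 2R chroman (by analogy with the known domino reaction of phytenal); a test run against the (S)-catalyst product by HPLC confirms the sense before scale-up.

## Route

Step 1
Reactants: 1 2,5-dimethylhydroquinone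
Product: 2 4-(benzyloxy)-2,5-dimethylphenol
Conditions: 1 (2.5 equiv), BnBr (1.0 equiv), K2CO3 (1.1 equiv), acetone, reflux, N2; excess 1 recovered
Reagents that add atoms: benzyl bromide, BrCc1ccccc1
Why: Williamson ether synthesis on a symmetrical diol, where an excess of 1 gives mainly the mono-ether, separable by chromatography from recovered 1 and the bis-ether.

Step 2
Reactants: 2 4-(benzyloxy)-2,5-dimethylphenol
Product: 3 5-(benzyloxy)-2-hydroxy-3,6-dimethylbenzaldehyde
Conditions: MgCl2 (1.5 equiv), Et3N (3.75 equiv), (CH2O)n (7 equiv), MeCN, reflux; 1 M HCl work-up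
Reagents that add atoms: paraformaldehyde (as formaldehyde), C=O
Why: Casnati–Skattebøl magnesium-phenoxide ortho-formylation, which reacts only ortho to the free OH, and 2 has a single free ortho position.

Step 3
Reactants: 4 natural phytol
Product: 5 (2E,7R,11R)-phytenal
Conditions: activated MnO2 (15 equiv), hexane, rt
Reagents that add atoms: none
Why: Selective allylic alcohol oxidation that leaves C7 and C11 untouched; any E/Z drift is harmless because step 4 passes through a dienamine.

Step 4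
Reactants: 3 5-(benzyloxy)-2-hydroxy-3,6-dimethylbenzaldehyde; 5 (2E,7R,11R)-phytenal
Product: 9 bridged tricyclic lactol (2R,4R), via phytenal dienamine 6 (not isolated), via vinylogous aldol enal 7 (not isolated), via chromanol aldehyde 8 (not isolated)
Conditions: (R)-2-{bis[3,5-bis(trifluoromethyl)phenyl](trimethylsilyloxy)methyl}pyrrolidine (30 mol%), PhCO2H (30 mol%), toluene, rt, 3 d
Reagents that add atoms: none
Why: Amine-catalysed domino vinylogous aldol/oxa-Michael reaction in which the unhindered exocyclic γ-carbon of dienamine 6 adds to the aldehyde of 3 (intermolecular aldol, C3–C4 bond), the phenol oxygen then closes onto the iminium ion of 7 to set C2 as R, and only the 2,4-cis hydroxy aldehyde 8 can be trapped as lactol 9, so the reversible C4 centre (R, removed in step 6) is funnelled to match C2.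

Step 5
Reactants: 9 bridged tricyclic lactol
Product: 10 bridged δ-lactone (2R,4R)
Conditions: PhI(OAc)2 (1.3 equiv), TEMPO (10 mol%), CH2Cl2, rt
Reagents that add atoms: none
Why: Oxoammonium (TEMPO) oxidation of a lactol to the lactone, in which both anomers converge and no stereocentre is touched.

Step 6
Reactants: 10 bridged δ-lactone
Product: 11 2-{(2R)-6-(benzyloxy)-5,8-dimethyl-2-[(4R,8R)-4,8,12-trimethyltridecyl]chroman-2-yl}acetic acid
Conditions: Et3SiH (3 equiv), TFA (10 equiv), CH2Cl2, 0 °C to rt; aqueous work-up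
Reagents that add atoms: none
Why: Ionic hydrogenation, in which the protonated lactone ionises at the benzylic C4–O bond (cation stabilised by the ortho ring oxygen) and is reduced by silane hydride, removing the C4 centre while no bond at C2 is broken.

Step 7
Reactants: 11 chroman-2-acetic acid
Product: 14 (2R,4'R,8'R)-β-tocopherol benzyl ether, via acid chloride 12 (not isolated), via Barton ester 13 (not isolated)
Conditions: (COCl)2, cat. DMF, CH2Cl2, 0 °C to rt; then 2-mercaptopyridine N-oxide sodium salt, cat. DMAP, t-BuSH (10 equiv), toluene, 80 °C, W lamp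
Reagents that add atoms: none
Why: Barton reductive decarboxylation, in which the thiohydroxamate ester gives a primary radical that takes hydrogen from t-BuSH faster than it can fragment, turning CH2CO2H into the C2 methyl with C2 untouched (2R retained).

Step 8
Reactants: 14 (2R,4'R,8'R)-β-tocopherol benzyl ether
Product: 15 (2R,4'R,8'R)-β-tocopherol
Conditions: H2 (1 atm), 10% Pd/C, EtOAc, rt
Reagents that add atoms: none
Why: Catalytic hydrogenolysis of the aryl benzyl ether, with nothing else in 14 reducible and no stereocentre affected.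

## Compound list

1 | 2,5-dimethylhydroquinone (2,5-dimethylbenzene-1,4-diol) | Cc1cc(O)c(C)cc1O | starting material
2 | 4-(benzyloxy)-2,5-dimethylphenol | Cc1cc(OCc2ccccc2)c(C)cc1O | intermediate
3 | 5-(benzyloxy)-2-hydroxy-3,6-dimethylbenzaldehyde | Cc1cc(OCc2ccccc2)c(C)c(C=O)c1O | intermediate
4 | natural phytol, (2E,7R,11R)-3,7,11,15-tetramethylhexadec-2-en-1-ol | OC/C=C(\C)CCC[C@H](C)CCC[C@H](C)CCCC(C)C | starting material
5 | (2E,7R,11R)-phytenal, (2E,7R,11R)-3,7,11,15-tetramethylhexadec-2-enal | O=C/C=C(\C)CCC[C@H](C)CCC[C@H](C)CCCC(C)C | intermediate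
6 | dienamine of 5 with the catalyst: (2R)-2-{bis[3,5-bis(trifluoromethyl)phenyl](trimethylsilyloxy)methyl}-1-[(1E,7R,11R)-7,11,15-trimethyl-3-methylidenehexadec-1-en-1-yl]pyrrolidine | C[Si](C)(C)OC(c1cc(cc(c1)C(F)(F)F)C(F)(F)F)(c1cc(cc(c1)C(F)(F)F)C(F)(F)F)[C@H]1CCCN1/C=C/C(=C)CCC[C@H](C)CCC[C@H](C)CCCC(C)C | intermediate (not isolated)
7 | vinylogous aldol adduct, drawn as the free enal (reacts on as its iminium ion; E/Z not fixed): (5R)-5-[5-(benzyloxy)-2-hydroxy-3,6-dimethylphenyl]-5-hydroxy-3-[(4R,8R)-4,8,12-trimethyltridecyl]pent-2-enal | O=CC=C(CCC[C@H](C)CCC[C@H](C)CCCC(C)C)C[C@@H](O)c1c(C)c(OCc2ccccc2)cc(C)c1O | intermediate (not isolated)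
8 | 2-{(2R,4R)-6-(benzyloxy)-4-hydroxy-5,8-dimethyl-2-[(4R,8R)-4,8,12-trimethyltridecyl]chroman-2-yl}acetaldehyde | Cc1cc(OCc2ccccc2)c(C)c3c1O[C@](CC=O)(CCC[C@H](C)CCC[C@H](C)CCCC(C)C)C[C@H]3O | intermediate (not isolated)
9 | bridged lactol of 8: cyclic hemiacetal between the 4-OH and the 2-CH2CHO arm (2,6-methano-1,5-benzodioxocin-4-ol skeleton; chroman centres 2R,4R; anomer mixture) | Cc1cc(OCc2ccccc2)c(C)c3c1O[C@]4(CCC[C@H](C)CCC[C@H](C)CCCC(C)C)C[C@H]3OC(O)C4 | intermediate
10 | bridged δ-lactone: lactone between the 4-O and the 2-CH2CO arm of the (2R,4R)-chroman (2,6-methano-1,5-benzodioxocin-4-one skeleton) | Cc1cc(OCc2ccccc2)c(C)c3c1O[C@]4(CCC[C@H](C)CCC[C@H](C)CCCC(C)C)C[C@H]3OC(=O)C4 | intermediate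
11 | 2-{(2R)-6-(benzyloxy)-5,8-dimethyl-2-[(4R,8R)-4,8,12-trimethyltridecyl]chroman-2-yl}acetic acid | Cc1cc(OCc2ccccc2)c(C)c3c1O[C@](CC(=O)O)(CCC[C@H](C)CCC[C@H](C)CCCC(C)C)CC3 | intermediate
12 | acid chloride of 11 | Cc1cc(OCc2ccccc2)c(C)c3c1O[C@](CC(=O)Cl)(CCC[C@H](C)CCC[C@H](C)CCCC(C)C)CC3 | intermediate (not isolated)
13 | Barton ester of 11 (2-thioxopyridin-1(2H)-yl ester) | Cc1cc(OCc2ccccc2)c(C)c3c1O[C@](CC(=O)On4ccccc4=S)(CCC[C@H](C)CCC[C@H](C)CCCC(C)C)CC3 | intermediate (not isolated)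
14 | (2R,4'R,8'R)-β-tocopherol benzyl ether, (2R)-6-(benzyloxy)-2,5,8-trimethyl-2-[(4R,8R)-4,8,12-trimethyltridecyl]chroman | Cc1cc(OCc2ccccc2)c(C)c3c1O[C@](C)(CCC[C@H](C)CCC[C@H](C)CCCC(C)C)CC3 | intermediate
15 | (2R,4'R,8'R)-β-tocopherol | Cc1cc(O)c(C)c2c1O[C@](C)(CCC[C@H](C)CCC[C@H](C)CCCC(C)C)CC2 | target

## Step count and risks

Total step count: 8. Longest linear sequence: 7 steps (1 → 2 → 3 → 9 → 10 → 11 → 14 → 15); the phytol branch joins at step 4.

The 2-epimer content of the final product is fixed in step 4 and cannot easily be removed later, so it is checked by chiral HPLC at 9 or 10.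

**Step 4 (domino aldol/oxa-Michael).** The risks are low conversion with the hindered aldehyde, competing oxa-Michael/aldol condensation to a 2H-chromene-3-carbaldehyde, and insufficient or wrong facial control at C2. The fallback sets out from 4 (and uses 2) and comes back at 14; it fixes C2 by Sharpless epoxidation and closes the pyran ring by aryl C–O coupling with retention. Phytol 4 is epoxidised with Ti(OiPr)4, D-(−)-diethyl tartrate and t-BuOOH (4 Å sieves, CH2Cl2, −20 °C) to (2R,3R)-2,3-epoxyphytol F1. Appel chlorination (PPh3, CCl4, NaHCO3) gives the epoxy chloride F2. n-BuLi (3.5 equiv, THF, −35 °C) converts it, with retention at the carbinol carbon, into (3R,7R,11R)-3,7,11,15-tetramethylhexadec-1-yn-3-ol F3. In parallel, phenol 2 is iodinated ortho to the OH (NIS, cat. TsOH, MeCN) to 4-(benzyloxy)-2-iodo-3,6-dimethylphenol F4 and converted with Tf2O/pyridine into the iodo aryl triflate F5. Sonogashira coupling of F3 with F5 at the iodide (PdCl2(PPh3)2, CuI, Et3N, DMF, 50 °C) gives the alkynyl triflate F6. Hydrogenation of the triple bond (H2, PtO2, EtOAc) gives the saturated hydroxy triflate F7. Intramolecular C–O coupling (Pd(OAc)2, 2-(di-tert-butylphosphino)-1,1'-binaphthyl, Cs2CO3, toluene, 80 °C) closes the pyran ring without touching the carbinol C–O bond and delivers 14.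

**Step 7 (Barton decarboxylation).** The risks are the hindered neopentyl-type acid and ring opening of the β-aryloxy radical. The fallback sets out from 11 and comes back at 14; it replaces the radical step by a metal-mediated decarbonylation. LiAlH4 (THF, 0 °C) reduces 11 to the chroman-2-ethanol F10. Dess–Martin periodinane (NaHCO3, CH2Cl2) gives the chroman-2-acetaldehyde F11. Stoichiometric RhCl(PPh3)3 in refluxing toluene (Tsuji–Wilkinson decarbonylation) converts CH2CHO into the C2 methyl and gives 14.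

**Step 6 (ionic hydrogenation).** The risks are incomplete C–O cleavage and loss of C2 integrity through a chromene formed from the C4 cation. The fallback sets out from 10 and comes back at 11; it uses heterogeneous hydrogenolysis instead of a cation. H2 (4 bar) over Pd(OH)2/C in EtOAc/AcOH cleaves the benzylic lactone C–O bond and the benzyl ether together to give the phenolic acid F8. BnBr/K2CO3 in DMF gives the benzyl ester benzyl ether F9. LiOH in THF/MeOH/H2O hydrolyses the ester to 11.

## Further compounds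

F1 | step 4 | (2R,3R,7R,11R)-2,3-epoxy-3,7,11,15-tetramethylhexadecan-1-ol | OC[C@H]1O[C@]1(C)CCC[C@H](C)CCC[C@H](C)CCCC(C)C
F2 | step 4 | (2S,3R,7R,11R)-1-chloro-2,3-epoxy-3,7,11,15-tetramethylhexadecane | ClC[C@H]1O[C@]1(C)CCC[C@H](C)CCC[C@H](C)CCCC(C)C
F3 | step 4 | (3R,7R,11R)-3,7,11,15-tetramethylhexadec-1-yn-3-ol | C#C[C@@](O)(C)CCC[C@H](C)CCC[C@H](C)CCCC(C)C
F4 | step 4 | 4-(benzyloxy)-2-iodo-3,6-dimethylphenol | Cc1cc(OCc2ccccc2)c(C)c(I)c1O
F5 | step 4 | 4-(benzyloxy)-2-iodo-3,6-dimethylphenyl trifluoromethanesulfonate | Cc1cc(OCc2ccccc2)c(C)c(I)c1OS(=O)(=O)C(F)(F)F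
F6 | step 4 | 4-(benzyloxy)-2-[(3R,7R,11R)-3-hydroxy-3,7,11,15-tetramethylhexadec-1-yn-1-yl]-3,6-dimethylphenyl trifluoromethanesulfonate | Cc1cc(OCc2ccccc2)c(C)c(C#C[C@@](O)(C)CCC[C@H](C)CCC[C@H](C)CCCC(C)C)c1OS(=O)(=O)C(F)(F)F
F7 | step 4 | 4-(benzyloxy)-2-[(3R,7R,11R)-3-hydroxy-3,7,11,15-tetramethylhexadecyl]-3,6-dimethylphenyl trifluoromethanesulfonate | Cc1cc(OCc2ccccc2)c(C)c(CC[C@@](O)(C)CCC[C@H](C)CCC[C@H](C)CCCC(C)C)c1OS(=O)(=O)C(F)(F)F
F8 | step 6 | 2-{(2R)-6-hydroxy-5,8-dimethyl-2-[(4R,8R)-4,8,12-trimethyltridecyl]chroman-2-yl}acetic acid | Cc1cc(O)c(C)c2c1O[C@](CC(=O)O)(CCC[C@H](C)CCC[C@H](C)CCCC(C)C)CC2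
F9 | step 6 | benzyl 2-{(2R)-6-(benzyloxy)-5,8-dimethyl-2-[(4R,8R)-4,8,12-trimethyltridecyl]chroman-2-yl}acetate | Cc1cc(OCc2ccccc2)c(C)c3c1O[C@](CC(=O)OCc4ccccc4)(CCC[C@H](C)CCC[C@H](C)CCCC(C)C)CC3
F10 | step 7 | 2-{(2R)-6-(benzyloxy)-5,8-dimethyl-2-[(4R,8R)-4,8,12-trimethyltridecyl]chroman-2-yl}ethanol | Cc1cc(OCc2ccccc2)c(C)c3c1O[C@](CCO)(CCC[C@H](C)CCC[C@H](C)CCCC(C)C)CC3
F11 | step 7 | 2-{(2R)-6-(benzyloxy)-5,8-dimethyl-2-[(4R,8R)-4,8,12-trimethyltridecyl]chroman-2-yl}acetaldehyde | Cc1cc(OCc2ccccc2)c(C)c3c1O[C@](CC=O)(CCC[C@H](C)CCC[C@H](C)CCCC(C)C)CC3
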